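**Retrosynthetic overview**

1. Target 28 is a labdane. Ring A (C1–C5, C10) carries C4(Me)(CO2H); ring B (C5–C10) carries C8–CO2H and the C9–C11–C12–butenolide chain. The strategy rests on one feature: the quaternary, methyl-bearing C10 is β and C5 is α to a latent C4 carbonyl of ring A.
2. Key disconnection: C9–C10 and C5–C6 are formed together by enantioselective copper-catalysed conjugate addition of a 2-alkenylaluminium (C9, C11, C12) to 3-methylcyclohex-2-enone (ring A, bought), with allylation of the enolate at C5.
3. Ring B is closed second. Ozonolysis turns allyl into the C7 aldehyde and the methylidene into the C9 ketone, C8 arrives as a phosphonoacetate, and an intramolecular Horner–Wadsworth–Emmons reaction gives C8=C9. Conjugate reduction and equilibration then set C9 and C8.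
4. The C4 ketone becomes a masked C19 aldehyde (Wittig, acetal). The 4α-methyl is introduced only in the trans-decalin, where the axial C20 methyl directs it, and C19 is oxidised to the acid near the end.
5. The butenolide ring is bought and joined last through C12–C13 (Negishi coupling). Ring order: A (commercial), B (step 9), butenolide (step 16).

Key step: step 2

**Remarks before the steps**

- Labdane numbering is used for all intermediates: C17 is the carboxyl carbon on C8, C18 the 4α-methyl, C19 the 4β carbon, C20 the methyl on C10; α is the face opposite C20.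
- The silyl group is tert-butyldiphenylsilyl (TBDPS), because the ether must survive PPTS/MeOH (step 4) and aqueous acid (step 12).
- Assumption: the sense of induction of the chiral carbene is assigned by analogy only. The ligand enantiomer that gives (S) at C3 of 8 (labdane C10) is used; both enantiomers are accessible from (S,S)- or (R,R)-1,2-diphenylethylenediamine.

**Route**

Step 1
Reactants: 1 but-3-yn-1-ol
Product: 2 tert-butyl(but-3-yn-1-yloxy)diphenylsilane
Conditions: TBDPSCl, imidazole, DMF, 0 °C → rt
Reagents that add atoms: tert-butyl(chloro)diphenylsilane, CC(C)(C)[Si](Cl)(c1ccccc1)c1ccccc1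
Why: Standard silylation of a primary alcohol; the alkyne is untouched and no stereocentre is involved.

Step 2
Reactants: 2 tert-butyl(but-3-yn-1-yloxy)diphenylsilane; 3 3-methylcyclohex-2-en-1-one; 4 allyl iodide
Product: 8 (2R,3S)-2-allyl-3-methyl-3-[4-(tert-butyldiphenylsilyloxy)but-1-en-2-yl]cyclohexan-1-one, via alkenylaluminium 5 (not isolated), via aluminium enolate 6 (not isolated), via lithium aluminate enolate 7 (not isolated)
Conditions: (a) 2 (2.2 equiv), i-Bu2AlH (2.0 equiv), NiCl2(dppp) (3 mol%), THF, 0 → 22 °C; (b) 3 (1.0 equiv), CuCl2·2H2O (5 mol%), chiral 4,5-diphenylimidazolinium sulfonate (N-2,6-diethylphenyl, N-2-sulfonatoaryl) pre-treated with Ag2O (5 mol%), THF, −78 → −40 °C; (c) MeLi, −78 °C; (d) 4 (excess), DMPU, −78 → 0 °C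
Reagents that add atoms: none
Why: NiCl2(dppp)-catalysed hydroalumination places aluminium on the internal carbon of 2; the 2-alkenyl group of 5 is then transmetalated to the chiral carbene–copper centre and adds 1,4 to 3, the ligand selecting the enone face and creating quaternary C10 ((S) at C3 of 8). MeLi converts the aluminium enolate 6 into the more nucleophilic aluminate 7, whose C5 is allylated by 4 in an SN2 reaction on the face anti to the branched alkenyl group, so that allyl and alkenyl end up trans (substrate control by the adjacent quaternary centre). The closest known reaction type is the copper-catalysed enantioselective conjugate addition of alkenylaluminium reagents to β-substituted cyclic enones with alkylation of the aluminium enolate. No ring is closed; the skeletal bonds C9–C10 and C5–C6 are formed and ring A is carried in from 3. The step needs enantioselectivity at C10, transfer of alkenyl rather than isobutyl, C- rather than O-allylation, and trans diastereoselectivity at C5. These should be secured, in that order, by the bidentate sulfonate carbene, by the faster migration of sp2 ligands from aluminium to copper, by the soft iodide electrophile on the ate complex, and by the size difference between alkenyl and methyl on C10.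

Step 3
Reactants: 8 (2R,3S)-2-allyl-3-methyl-3-[4-(tert-butyldiphenylsilyloxy)but-1-en-2-yl]cyclohexan-1-one
Product: 9 methoxymethylidene enol ether of 8 (C4=C19H–OMe, E/Z mixture; C5 and C10 as in 8)
Conditions: Ph3P(Cl)CH2OMe (3 equiv), t-BuOK (2.9 equiv), THF, 0 °C; then 8, rt → 45 °C
Reagents that add atoms: (methoxymethyl)triphenylphosphonium chloride, COC[P+](c1ccccc1)(c1ccccc1)c1ccccc1.[Cl-]
Why: Wittig methoxymethylenation turns the hindered C4 ketone into a one-carbon-longer masked aldehyde (C19); excess ylide compensates for slow addition, and no stereocentre is created (alkene geometry is irrelevant).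

Step 4
Reactants: 9 methoxymethylidene enol ether of 8
Product: 10 dimethyl acetal: 2-allyl-1-(dimethoxymethyl)-3-methyl-3-[4-(tert-butyldiphenylsilyloxy)but-1-en-2-yl]cyclohexane (C4 epimers; C5 and C10 as in 8)
Conditions: MeOH, PPTS (10 mol%), rt
Reagents that add atoms: methanol, CO
Why: Acid-catalysed addition of methanol to the enol ether through the oxocarbenium ion gives the acetal and removes the ozone-sensitive enol ether; the new C4 centre forms as a mixture that is erased in step 13.

Step 5
Reactants: 10 dimethyl acetal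
Product: 11 keto aldehyde: C7 aldehyde (CH2CHO on C5) and C9 ketone (C10–CO–CH2CH2OTBDPS), acetal on C4
Conditions: O3, CH2Cl2/MeOH 4:1, NaHCO3, −78 °C, stopped at first persistent blue; Me2S, −78 °C → rt
Reagents that add atoms: ozone, [O-][O+]=O
Why: Ozonolysis with reductive work-up cleaves both alkenes (allyl to the C7 aldehyde, methylidene to the C9 ketone) much faster than ozone attacks the acetal C–H or the arenes; no stereocentre is touched.

Step 6
Reactants: 11 keto aldehyde
Product: 12 hydroxy ketone: C7 primary alcohol (CH2CH2OH on C5), C9 ketone retained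
Conditions: NaBH4, MeOH/CH2Cl2, −78 → −40 °C
Reagents that add atoms: none
Why: Chemoselective hydride reduction: the unhindered aldehyde is reduced at low temperature, while the ketone flanked by quaternary C10 is not.

Step 7
Reactants: 12 hydroxy ketone
Product: 13 iodo ketone: C7 primary iodide (CH2CH2I on C5)
Conditions: I2, PPh3, imidazole, CH2Cl2, 0 °C → rt
Reagents that add atoms: iodine, II
Why: Garegg–Samuelsson iodination of a primary alcohol; the imidazole buffer keeps acetal and silyl ether intact, and any cyclic hemiketal form of 12 is drained through the open alcohol.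

Step 8
Reactants: 13 iodo ketone; 14 tert-butyl 2-(diethoxyphosphoryl)acetate
Product: 15 keto phosphonate: tert-butyl 2-(diethoxyphosphoryl)butanoate whose C4 of the chain (labdane C6) is attached to C5; C8 carries P and CO2tBu (C8 and C4 epimers)
Conditions: 14 (1.6 equiv), NaH (1.5 equiv), DMF, 0 °C → rt; then 13, rt → 45 °C
Reagents that add atoms: none
Why: SN2 alkylation of the sodium phosphonoacetate carbanion by the primary iodide brings in C8 with its carboxyl (C17) and the phosphonate; the stabilised anion is too weak a base to enolise the C9 ketone, and the C8 mixture is of no consequence.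

Step 9
Reactants: 15 keto phosphonate
Product: 16 bicyclic enoate: tert-butyl labd-8(9)-en-17-oate core, trans-fused (5α-H, 10β-Me), C4–CH(OMe)2, C12–OTBDPS
Conditions: NaH (1.3 equiv), THF, 0 °C → 60 °C
Reagents that add atoms: none
Why: Intramolecular Horner–Wadsworth–Emmons olefination: the C8 phosphonate carbanion attacks the C9 ketone and closes the six-membered ring B as the tetrasubstituted C8=C9 enoate. The trans relationship of C5–H and C10–Me from step 2 becomes the trans ring fusion, and the low equilibrium concentration of ketone enolate should keep β-elimination of the silyloxy group negligible.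

Step 10
Reactants: 16 bicyclic enoate
Product: 17 saturated ester: 9α-H (C11 chain β, equatorial), C8 as an epimer mixture
Conditions: Mg turnings (15 equiv), MeOH/THF, 0 °C → rt
Reagents that add atoms: none
Why: Dissolving-metal (single-electron) conjugate reduction of the α,β-unsaturated ester; C9 is protonated in the radical anion from the α face, anti to the adjacent axial C20 methyl, which puts H-9 α and the side chain equatorial, and the tert-butyl ester resists methanolysis.

Step 11
Reactants: 17 saturated ester (C8 epimers)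
Product: 18 8α-ester: tert-butyl ester equatorial (8β-H), 9α-H, 5α-H, 10β-Me; C4–CH(OMe)2 (C4 epimers)
Conditions: t-BuOK (0.3 equiv), t-BuOH/THF, 40 °C
Reagents that add atoms: none
Why: Base-mediated epimerisation through the ester enolate funnels C8 to the equatorial ester, because the axial epimer has a 1,3-diaxial clash with the C10 methyl; tert-butoxide cannot transesterify a tert-butyl ester.

Step 12
Reactants: 18 8α-ester
Product: 19 C19 aldehyde (C4–CHO, C4 epimers), other centres as in 18
Conditions: TsOH·H2O (10 mol%), acetone/H2O 10:1, rt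
Reagents that add atoms: water, O
Why: Mild acid-catalysed hydrolysis of a dimethyl acetal; the TBDPS ether and the tert-butyl ester tolerate dilute aqueous acid, and C4 stays a mixture.

Step 13
Reactants: 19 C19 aldehyde
Product: 21 4α-methyl-4β-formyl compound (C19 aldehyde axial, C18 methyl equatorial), via potassium enolate 20 (not isolated)
Conditions: t-BuOK (1.3 equiv), THF/t-BuOH, 0 °C; MeI (3 equiv), 0 °C → rt
Reagents that add atoms: iodomethane, CI
Why: C-alkylation of the enolate of an α-branched aldehyde; only C4–H is acidic enough for t-BuOK (the ester is about eight pK units weaker). MeI approaches the exocyclic enolate of the rigid trans-decalin on the equatorial α face, away from the axial C20 methyl, which sets C4 with the methyl α and the formyl β.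

Step 14
Reactants: 21 4α-methyl-4β-formyl compound
Product: 22 C12 primary alcohol
Conditions: Bu4NF, AcOH, THF, rt
Reagents that add atoms: none
Why: Fluoride cleavage of the silyl ether, buffered with acetic acid so that no alkoxide is available to lactonise onto C17; the tert-butyl ester and the non-enolisable aldehyde are inert.

Step 15
Reactants: 22 C12 primary alcohol
Product: 23 C12 primary iodide
Conditions: I2, PPh3, imidazole, CH2Cl2, 0 °C → rt
Reagents that add atoms: iodine, II
Why: Garegg–Samuelsson iodination of a primary alcohol; the hindered aldehyde and the ester are unaffected.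

Step 16
Reactants: 23 C12 primary iodide; 24 3-bromofuran-2(5H)-one
Product: 26 butenolide aldehyde (C12–C13 bond to the 2-oxo-2,5-dihydrofuran-3-yl ring; C19 aldehyde, C17 tert-butyl ester), via alkylzinc iodide 25 (not isolated)
Conditions: Zn dust (activated with BrCH2CH2Br and Me3SiCl), LiCl, THF, 40 °C; then 24, PdCl2(dppf) (5 mol%), THF/DMF, rt → 45 °C
Reagents that add atoms: none
Why: Zinc inserts into the primary C–I bond, and Negishi coupling (oxidative addition of zerovalent palladium into the activated C–Br bond, transmetalation, reductive elimination) joins C12 to C13. The coupling of alkylzinc halides with α-halo-α,β-unsaturated carbonyl compounds is known, and ester, lactone and the neopentyl aldehyde are tolerated by the organozinc.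

Step 17
Reactants: 26 butenolide aldehyde
Product: 27 C19 acid with C17 tert-butyl ester
Conditions: NaClO2, NaH2PO4, 2-methylbut-2-ene, t-BuOH/H2O, 0 °C → rt
Reagents that add atoms: sodium chlorite, [Na+].[O-]Cl=O
Why: Pinnick oxidation takes the hindered aldehyde to the acid; the scavenger removes hypochlorite so the butenolide alkene is spared, and quaternary C4 cannot epimerise.

Step 18
Reactants: 27 C19 acid with C17 tert-butyl ester
Product: 28 (1S,4aR,5S,6R,8aR)-1,4a-dimethyl-5-[2-(2-oxo-2,5-dihydrofuran-3-yl)ethyl]decahydronaphthalene-1,6-dicarboxylic acid (target)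
Conditions: CF3CO2H/CH2Cl2 1:3, 0 °C → rt
Reagents that add atoms: none
Why: Acidolysis of the tert-butyl ester with loss of the tert-butyl cation frees the C17 acid; the butenolide and the C19 acid are stable to the acid, and C8 already has its thermodynamic configuration.

**Compound list**

1 | but-3-yn-1-ol | C#CCCO | starting material
2 | tert-butyl(but-3-yn-1-yloxy)diphenylsilane | C#CCCO[Si](c1ccccc1)(c1ccccc1)C(C)(C)C | intermediate
3 | 3-methylcyclohex-2-en-1-one | CC1=CC(=O)CCC1 | starting material
4 | allyl iodide (3-iodoprop-1-ene) | C=CCI | starting material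
5 | diisobutyl[4-(tert-butyldiphenylsilyloxy)but-1-en-2-yl]aluminium (not isolated) | C=C(CCO[Si](c1ccccc1)(c1ccccc1)C(C)(C)C)[Al](CC(C)C)CC(C)C | intermediate
6 | diisobutylaluminium enolate of (3S)-3-methyl-3-[4-(tert-butyldiphenylsilyloxy)but-1-en-2-yl]cyclohexanone (not isolated) | C[C@]1(C(=C)CCO[Si](c2ccccc2)(c2ccccc2)C(C)(C)C)CCCC(O[Al](CC(C)C)CC(C)C)=C1 | intermediate
7 | lithium methyl(diisobutyl)aluminate enolate of the same ketone (not isolated) | C[C@]1(C(=C)CCO[Si](c2ccccc2)(c2ccccc2)C(C)(C)C)CCCC(O[Al-](C)(CC(C)C)CC(C)C)=C1.[Li+] | intermediate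
8 | (2R,3S)-2-allyl-3-methyl-3-[4-(tert-butyldiphenylsilyloxy)but-1-en-2-yl]cyclohexan-1-one (allyl trans to the butenyl group, cis to methyl) | C[C@]1(C(=C)CCO[Si](c2ccccc2)(c2ccccc2)C(C)(C)C)CCCC(=O)[C@@H]1CC=C | intermediate
9 | methoxymethylidene enol ether of 8 (E/Z mixture) | C[C@]1(C(=C)CCO[Si](c2ccccc2)(c2ccccc2)C(C)(C)C)CCCC(=COC)[C@@H]1CC=C | intermediate
10 | dimethyl acetal, 2-allyl-1-(dimethoxymethyl)-3-methyl-3-[4-(tert-butyldiphenylsilyloxy)but-1-en-2-yl]cyclohexane (C4 epimers) | C[C@]1(C(=C)CCO[Si](c2ccccc2)(c2ccccc2)C(C)(C)C)CCCC(C(OC)OC)[C@@H]1CC=C | intermediate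
11 | keto aldehyde, 2-[2-(dimethoxymethyl)-6-methyl-6-(3-silyloxypropanoyl)cyclohexyl]acetaldehyde | C[C@]1(C(=O)CCO[Si](c2ccccc2)(c2ccccc2)C(C)(C)C)CCCC(C(OC)OC)[C@@H]1CC=O | intermediate
12 | hydroxy ketone (2-hydroxyethyl on C5, C9 ketone) | C[C@]1(C(=O)CCO[Si](c2ccccc2)(c2ccccc2)C(C)(C)C)CCCC(C(OC)OC)[C@@H]1CCO | intermediate
13 | iodo ketone (2-iodoethyl on C5, C9 ketone) | C[C@]1(C(=O)CCO[Si](c2ccccc2)(c2ccccc2)C(C)(C)C)CCCC(C(OC)OC)[C@@H]1CCI | intermediate
14 | tert-butyl 2-(diethoxyphosphoryl)acetate | CCOP(=O)(CC(=O)OC(C)(C)C)OCC | starting material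
15 | keto phosphonate (C8 bears P(O)(OEt)2 and CO2tBu; C9 ketone) | C[C@]1(C(=O)CCO[Si](c2ccccc2)(c2ccccc2)C(C)(C)C)CCCC(C(OC)OC)[C@@H]1CCC(C(=O)OC(C)(C)C)P(=O)(OCC)OCC | intermediate
16 | bicyclic enoate, trans-fused, C8=C9, C17 tert-butyl ester, C4–CH(OMe)2, C12–OTBDPS | C[C@]12CCCC(C(OC)OC)[C@@H]1CCC(C(=O)OC(C)(C)C)=C2CCO[Si](c1ccccc1)(c1ccccc1)C(C)(C)C | intermediate
17 | saturated ester, 9α-H, C8 epimer mixture | C[C@]12CCCC(C(OC)OC)[C@@H]1CCC(C(=O)OC(C)(C)C)[C@@H]2CCO[Si](c1ccccc1)(c1ccccc1)C(C)(C)C | intermediate
18 | 8α (equatorial) tert-butyl ester, 9α-H, 5α-H, 10β-Me, C4–CH(OMe)2 | C[C@]12CCCC(C(OC)OC)[C@@H]1CC[C@@H](C(=O)OC(C)(C)C)[C@@H]2CCO[Si](c1ccccc1)(c1ccccc1)C(C)(C)C | intermediate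
19 | C19 aldehyde (C4 epimers) | C[C@]12CCCC(C=O)[C@@H]1CC[C@@H](C(=O)OC(C)(C)C)[C@@H]2CCO[Si](c1ccccc1)(c1ccccc1)C(C)(C)C | intermediate
20 | potassium enolate of 19 (C4=C19–OK, not isolated) | C[C@]12CCCC(=C[O-])[C@@H]1CC[C@@H](C(=O)OC(C)(C)C)[C@@H]2CCO[Si](c1ccccc1)(c1ccccc1)C(C)(C)C.[K+] | intermediate
21 | 4α-methyl-4β-formyl compound | C[C@]12CCC[C@](C)(C=O)[C@@H]1CC[C@@H](C(=O)OC(C)(C)C)[C@@H]2CCO[Si](c1ccccc1)(c1ccccc1)C(C)(C)C | intermediate
22 | C12 primary alcohol | C[C@]12CCC[C@](C)(C=O)[C@@H]1CC[C@@H](C(=O)OC(C)(C)C)[C@@H]2CCO | intermediate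
23 | C12 primary iodide | C[C@]12CCC[C@](C)(C=O)[C@@H]1CC[C@@H](C(=O)OC(C)(C)C)[C@@H]2CCI | intermediate
24 | 3-bromofuran-2(5H)-one | O=C1OCC=C1Br | starting material
25 | C12 alkylzinc iodide (not isolated) | C[C@]12CCC[C@](C)(C=O)[C@@H]1CC[C@@H](C(=O)OC(C)(C)C)[C@@H]2CC[Zn]I | intermediate
26 | butenolide aldehyde (C19 aldehyde, C17 tert-butyl ester) | C[C@]12CCC[C@](C)(C=O)[C@@H]1CC[C@@H](C(=O)OC(C)(C)C)[C@@H]2CCC1=CCOC1=O | intermediate
27 | C19 acid with C17 tert-butyl ester | C[C@]12CCC[C@](C)(C(=O)O)[C@@H]1CC[C@@H](C(=O)OC(C)(C)C)[C@@H]2CCC1=CCOC1=O | intermediate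
28 | (1S,4aR,5S,6R,8aR)-1,4a-dimethyl-5-[2-(2-oxo-2,5-dihydrofuran-3-yl)ethyl]decahydronaphthalene-1,6-dicarboxylic acid | C[C@]12CCC[C@](C)(C(=O)O)[C@@H]1CC[C@@H](C(=O)O)[C@@H]2CCC1=CCOC1=O | target

**Step count**

Total step count: 18. Longest linear sequence: 18 steps (1 → 28); 3, 4, 14 and 24 are bought.

**Steps most likely to fail, with fallbacks**

Step 2. The branched alkenyl group may transfer slowly or with poor enantioface discrimination, hydroalumination may give some of the terminal alane, and the one-pot allylation may erode the trans ratio at C5. Fallback, setting out from 2 and returning at 8, reverses the roles of the two carbon groups on C10. The alane 5, made as in step 2, is quenched with N-bromosuccinimide to give (3-bromobut-3-en-1-yloxy)(tert-butyl)diphenylsilane F1, which is purified from any regioisomer. Bromine–lithium exchange (t-BuLi, Et2O, −78 °C) gives [4-(tert-butyldiphenylsilyloxy)but-1-en-2-yl]lithium F2. This adds 1,2 to 3-ethoxycyclohex-2-en-1-one to give the lithium 3-ethoxy-1-alkenylcyclohex-2-en-1-olate F3, and aqueous HCl in the work-up removes ethanol to give 3-[4-(tert-butyldiphenylsilyloxy)but-1-en-2-yl]cyclohex-2-en-1-one F4 (Stork–Danheiser transposition). Copper-catalysed 1,4-addition of MeMgBr (Cu(OTf)2, chiral imidazolium-derived carbene, Et2O, −30 °C) then creates the same quaternary C10 and gives the bromomagnesium enolate F5, which is allylated with 4 (DMPU) to return to 8.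

Step 10. Electron transfer to the twisted, tetrasubstituted enoate may be incomplete, or protonation at C9 may lose its facial preference. Fallback, setting out from 16 and returning at 17: radical hydrogen-atom-transfer hydrogenation (Mn(dpm)3, PhSiH3, t-BuOOH, i-PrOH, rt) delivers a hydrogen atom to C9 from the α face and then quenches the ester-stabilised C8 radical. The C8 mixture obtained is 17 and is equilibrated in step 11; no new compound arises.

Step 16. Zinc insertion may be slow, or the sp3–sp2 coupling may suffer protodemetalation or β-hydride elimination. Fallback, setting out from 23 and returning at 26, replaces the cross-coupling by an enolate alkylation. 3-Bromodihydrofuran-2(3H)-one and thiophenol (Et3N) give 3-(phenylsulfanyl)dihydrofuran-2(3H)-one F6. Its potassium enolate F7 (KHMDS, THF/DMPU, −78 °C) is alkylated by iodide 23 to the 3-alkyl-3-(phenylsulfanyl) lactone F8; aldol addition to the neopentyl C19 aldehyde is reversible, whereas alkylation is not. Oxidation with mCPBA (1 equiv, −78 °C) gives the sulfoxide F9, and thermal syn-elimination towards the ring CH2 (toluene, 110 °C) gives 26.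

Further compounds
F1 | step 2 | (3-bromobut-3-en-1-yloxy)(tert-butyl)diphenylsilane | C=C(Br)CCO[Si](c1ccccc1)(c1ccccc1)C(C)(C)C
F2 | step 2 | [4-(tert-butyldiphenylsilyloxy)but-1-en-2-yl]lithium | [Li]C(=C)CCO[Si](c1ccccc1)(c1ccccc1)C(C)(C)C
F3 | step 2 | lithium 3-ethoxy-1-[4-(tert-butyldiphenylsilyloxy)but-1-en-2-yl]cyclohex-2-en-1-olate | CCOC1=CC([O-])(C(=C)CCO[Si](c2ccccc2)(c2ccccc2)C(C)(C)C)CCC1.[Li+]
F4 | step 2 | 3-[4-(tert-butyldiphenylsilyloxy)but-1-en-2-yl]cyclohex-2-en-1-one | C=C(CCO[Si](c1ccccc1)(c1ccccc1)C(C)(C)C)C1=CC(=O)CCC1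
F5 | step 2 | bromomagnesium enolate of (3S)-3-methyl-3-[4-(tert-butyldiphenylsilyloxy)but-1-en-2-yl]cyclohexanone | C[C@]1(C(=C)CCO[Si](c2ccccc2)(c2ccccc2)C(C)(C)C)CCCC(O[Mg]Br)=C1
F0 | step 10 | none | none
F6 | step 16 | 3-(phenylsulfanyl)dihydrofuran-2(3H)-one | O=C1OCCC1Sc1ccccc1
F7 | step 16 | potassium enolate of 3-(phenylsulfanyl)dihydrofuran-2(3H)-one | [O-]C1=C(Sc2ccccc2)CCO1.[K+]
F8 | step 16 | 3-alkyl-3-(phenylsulfanyl) lactone (saturated, C13 bears SPh; C19 aldehyde, C17 tert-butyl ester) | C[C@]12CCC[C@](C)(C=O)[C@@H]1CC[C@@H](C(=O)OC(C)(C)C)[C@@H]2CCC1(Sc3ccccc3)CCOC1=O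
F9 | step 16 | sulfoxide of F8 | C[C@]12CCC[C@](C)(C=O)[C@@H]1CC[C@@H](C(=O)OC(C)(C)C)[C@@H]2CCC1(S(=O)c3ccccc3)CCOC1=O
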